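## Structural features

Premarineosin A is built on a tetrahydropyran (O1, C2–C6). C2 is the spiro N,O-ketal carbon shared with ring B, a 3-methoxy-2H-pyrrole that carries pyrrole ring A on its imine carbon. C3 bears pyrrole ring D through C2', and the other α-carbon of ring D (C5') is tied back to C4 by a heptamethylene chain. C3, C4, the chain and the C2'–N–C5' edge of ring D therefore form a strained twelve-membered [9](2,5)pyrrolophane, trans-fused to the pyran. Three of the four stereocentres are contiguous (C2, C3, C4); the methyl-bearing C6 is 1,3 to C4 and flanks O1. Fragile groups are the spiroaminal (acid opens it to a prodiginine-type cation), the methoxy enol ether–imine unit, two electron-rich N–H pyrroles, and C3–H, which is epimerisable in every carbonyl-level precursor. The real difficulty is the ansa ring and the trans C3/C4 pair on it: an end-to-end closure pays the strain in the ring-forming step and gives no stereocontrol. The key step exploits that O1–C2–C3–C4–C5–C6 is a disguised allyl ester. With C2 as carboxyl carbon, C5=C6 as alkene and the O1–C6 bond in place of C3–C4, these six atoms are an Ireland–Claisen array, and the bond the shift forms is the one shared by the pyran and the twelve-membered ring.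

## Logic of the disconnections

33 ⇒ 30 + 31. The bond between the imine carbon of ring B and ring A is cut. Ring A is a terminal aryl group, and leaving it to the end keeps the complete acid-labile chromophore out of the route. The forward step must be a mild palladium coupling on an imidoyl triflate beside an N,O-spiroketal, with a nitrogen protecting group (in 32) that leaves under base.

30 ⇒ 29 ⇒ 27. The triflate is traced to the lactam, and both C–N bonds of ring B (N–C2 and N–C=O) are cut so that nitrogen enters as ammonia. C2 becomes a ketal carbon that can equilibrate. The forward step needs acyl attack by ammonia rather than displacement of the methoxy group, and the spiro centre must settle correctly under acid.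

27 ⇒ 25 ⇒ 23 + 24. The C2–alkyne bond and the C–OMe bond are cut. C2 returns to a lactone carbonyl and the three carbons of ring B come from 24. This leaves a bicyclic lactone with three stereocentres. The demands are single acetylide addition to an enolisable lactone and methoxide addition β to the ester.

23 ⇒ 22 ⇒ 21 ⇒ 20 ⇒ 18 ⇒ 17. The O1–C6 bond is cut and C6 is taken back through a methyl ketone to an alkene carbon. The pyran disappears and what remains is a carbocycle with two adjacent stereocentres, an acid and an (E)-propenyl group, which is what a [3,3] shift leaves behind. The demands are hydroboration at C6 only and reagent control in the ketone reduction.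

17 ⇒ 14 (key). C3–C4 is cut and O–C6 is re-formed, which expands the twelve-membered carbocycle to a sixteen-membered lactone. The strained ring and two stereocentres are exchanged for an unstrained macrolactone and one carbinol centre. The forward step needs one ketene acetal geometry and a chair transition state.

14 ⇒ 13. The lactone C–O bond is cut. The demand is high dilution and activation at room temperature, because the pyrrolylacetic acid decarboxylates easily.

13 ⇒ 11 ⇒ 5 + 9. The C(sp3)–C(sp2) bond between the heptamethylene chain and the alkene is cut. This brings in the (E)-allylic carbinol with geometry and configuration already fixed. It also avoids an acetylide alkylation followed by hydride trans-reduction, neither of which the ester, its acidic α-CH2 and the pyrrole N–H would survive. The demand is an organozinc coupling that tolerates N–H.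

5 ⇒ 4 ⇒ 3 + 2 ⇒ 1. The bond from C5' of the pyrrole to the chain is cut as an acylation followed by deoxygenation; the only free α-position secures regiochemistry.

9 ⇒ 7 ⇒ 6. The C–I bond is traced to a terminal alkyne by syn hydrometalation; the stereocentre comes from the chiral pool.

## Other disconnections considered

Alternative 1: The cut is inside ring D. Its two C–N bonds are opened to a conjugated diyne, and the sp–sp bond that becomes C3'–C4' is then cut, giving the bis-alkyne A1 (pyran methyl glycoside with ethynyl at C3 and a non-8-ynyl chain at C4). Forward, Cu(OAc)2 in pyridine at high dilution would couple the two terminal alkynes to the thirteen-membered cyclic 1,3-diyne A2. A CuCl-catalysed double hydroamination would then fold the diyne into the pyrrole, and glycoside hydrolysis and oxidation would reach 23, where the plans merge.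
- In its favour: all carbon stereocentres are set on an ordinary six-membered ring before any macrocycle exists, and the coupling needs no protecting groups. Ring D appears late and meets fewer reagents than in the chosen plan; on this point the alternative is the better one.
- Against it: a thirteen-membered ring must hold a nearly linear six-carbon rod while trans-fused to the pyran, near the lower limit for cyclic 1,3-diynes, so cyclodimerisation is the likely competitor. The hydroamination works best with primary amines, so nitrogen would carry a substituent that must be removed from inside an ansa ring.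
- Comparison: on structure the two are equal, since neither closes the twelve-membered ring end to end. On mechanism the copper coupling creates no stereocentre, whereas the sigmatropic contraction creates two. On step economy the alternative is probably longer, because the stereocentres of A1 need separate operations.

Alternative 2: The cut is the C2–C3 bond, leading to carbinol A3, in which O1 is already attached to ring B as a 2-alkoxy group and C3 carries a hydroxyl beside ring D. Forward, acid would ionise A3 to an azafulvenium ion stabilised by ring D, and the alkoxy-bearing α-carbon of ring B would attack it in an ipso sense. This closes the pyran and dearomatises ring B to the spiro 2H-pyrrole A4, one Boc removal from the target.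
- In its favour: it is the most convergent plan. It forms C2–C3, the pyran, the spiro centre and C3 in one event with the whole chromophore in place. In endgame step economy it is better than the chosen plan, which needs lactam activation and a cross-coupling.
- Against it: A3 is a 2-alkoxy-3-methoxypyrrole, very electron-rich and prone to oxidation and to collapse to the pyrrolinone. Attack at the free β-carbon of ring B or at nitrogen competes with ipso attack. Two stereocentres arise from a planar cation with only C4 and C6 to bias them. A3 also already contains the twelve-membered pyrrolophane, so the macrocycle problem is not solved.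
- Comparison: on structure it addresses the spiro unit, where the chosen plan is weakest, but not the ansa ring, where the chosen plan is strongest. On mechanism it is cationic and reversible, so it relies on product stability rather than on pericyclic chirality transfer. On step economy it is equal or better after the macrocycle; the total depends on how the ring of A3 is closed.

Alternative 3: The cut is both C–N bonds of ring D, giving the lactone-fused cyclotridecane-1,4-dione A5. Forward, ammonia (NH4OAc, AcOH, heat) would condense with both ketones across the ring (Paal–Knorr) to give the pyrrolophane lactone A6, which is the same compound as 23.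
- In its favour: the chemistry is classical and simple, and the macrocycle to be closed is an unstrained carbocycle. The pyrrole appears only after the carbocyclic work, which makes it better than the chosen plan in functional-group robustness. The endgame is identical, so the two are equal there.
- Against it: A5 needs a C–C macrocyclisation to a thirteen-membered ring rather than a sixteen-membered lactonisation. C3 lies between a ketone and the lactone carbonyl, so it is labile and largely enolised; ammonia would turn that ketone into a poorly reactive vinylogous carbamate. The flat pyrrole must form against ansa strain, so forcing acid and furan formation are concerns.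
- Comparison: on structure both make the strained ring from a larger relaxed one, so they are equal in concept. On mechanism the condensation creates no stereocentre, whereas the contraction creates two. On step economy the alternative would match the chosen plan only if A5, with its stereocentres, were short to make.

Key step: step 9

Remark: locants O1 and C2–C6 are those of the target's tetrahydropyran and are kept for all intermediates (ring D atoms are primed); 19 and 20 are C6 epimer mixtures and 25–28 are written without configuration at C2, since these centres are fixed in steps 13 and 16.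

Step 1
Reactants: 1 7-bromoheptanoic acid
Product: 2 7-bromoheptanoyl chloride
Conditions: (COCl)2, DMF (cat.), CH2Cl2, 0 °C → rt
Reagents that add atoms: oxalyl chloride, ClC(=O)C(=O)Cl
Why: Acid chloride formation with oxalyl chloride under DMF catalysis; only gases are released, so crude 2 can be used directly, and the primary bromide is inert.

Step 2
Reactants: 3 ethyl 2-(1H-pyrrol-2-yl)acetate; 2 7-bromoheptanoyl chloride
Product: 4 ethyl 2-[5-(7-bromoheptanoyl)-1H-pyrrol-2-yl]acetate
Conditions: Et2AlCl, CH2Cl2, 0 °C; then 2, 0 °C → rt
Reagents that add atoms: none
Why: Friedel–Crafts acylation of an N–H pyrrole mediated by Et2AlCl, which metalates nitrogen and takes up the HCl that would otherwise oligomerise the pyrrole. The free α-position C5' of a 2-alkylpyrrole is its most nucleophilic carbon; ester and bromide are spectators.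

Step 3
Reactants: 4 ethyl 2-[5-(7-bromoheptanoyl)-1H-pyrrol-2-yl]acetate
Product: 5 ethyl 2-[5-(7-bromoheptyl)-1H-pyrrol-2-yl]acetate
Conditions: BH3·THF, THF, 0 °C → rt; MeOH quench, aqueous work-up
Reagents that add atoms: none
Why: Borane deoxygenation of a 2-acylpyrrole: the carbonyl is a vinylogous amide and is reduced faster than the aliphatic ester, and the O-borylated carbinol ionises to an azafulvene that accepts a second hydride to give the methylene group. Borane does not touch the primary bromide.

Step 4
Reactants: 6 (R)-but-3-yn-2-ol
Product: 7 (R)-tert-butyl(but-3-yn-2-yloxy)dimethylsilane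
Conditions: TBSCl, imidazole, CH2Cl2, 0 °C → rt
Reagents that add atoms: tert-butyldimethylsilyl chloride, CC(C)(C)[Si](C)(C)Cl
Why: Imidazole-promoted silylation protects the carbinol for the hydrometalation and the organozinc coupling; the stereocentre is not involved.

Step 5
Reactants: 7 (R)-tert-butyl(but-3-yn-2-yloxy)dimethylsilane
Product: 9 (R,E)-tert-butyl[(4-iodobut-3-en-2-yl)oxy]dimethylsilane, via alkenylzirconocene chloride 8 (not isolated)
Conditions: Cp2Zr(H)Cl, THF, rt; then I2, 0 °C
Reagents that add atoms: iodine, II
Why: Schwartz hydrozirconation–iodination: syn addition of Zr–H places zirconium on the terminal carbon and iodinolysis proceeds with retention, which fixes the (E)-iodoalkene.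

Step 6
Reactants: 5 ethyl 2-[5-(7-bromoheptyl)-1H-pyrrol-2-yl]acetate; 9 (R,E)-tert-butyl[(4-iodobut-3-en-2-yl)oxy]dimethylsilane
Product: 11 ethyl 2-{5-[(8E,10R)-10-(tert-butyldimethylsilyloxy)undec-8-en-1-yl]-1H-pyrrol-2-yl}acetate, via alkylzinc bromide 10 (not isolated)
Conditions: Zn dust, I2 (cat.), DMA, 70 °C; then 9, Pd(PPh3)4 (cat.), rt → 40 °C
Reagents that add atoms: none
Why: Negishi C(sp3)–C(sp2) cross-coupling: zinc inserts into the primary C–Br bond under iodide catalysis and the alkylzinc couples with the iodoalkene with retention of geometry. Organozinc halides tolerate esters and are protonated only slowly by N–H groups of this acidity, so the (R,E)-allylic carbinol unit is installed in one step without acetylide or hydride reagents.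

Step 7
Reactants: 11 ethyl 2-{5-[(8E,10R)-10-(tert-butyldimethylsilyloxy)undec-8-en-1-yl]-1H-pyrrol-2-yl}acetate
Product: 13 2-{5-[(8E,10R)-10-hydroxyundec-8-en-1-yl]-1H-pyrrol-2-yl}acetic acid, via hydroxy ester 12 (not isolated)
Conditions: Bu4NF, THF, rt; then LiOH, H2O/MeOH, 0 °C → rt; 1 M HCl to pH 4 at 0 °C
Reagents that add atoms: lithium hydroxide, [Li+].[OH-]
Why: Fluoride desilylation followed in the same flask by ester saponification. Acidification is cold and stops at pH 4 because pyrrol-2-ylacetic acids decarboxylate in strong acid; 13 is used at once.

Step 8
Reactants: 13 2-{5-[(8E,10R)-10-hydroxyundec-8-en-1-yl]-1H-pyrrol-2-yl}acetic acid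
Product: 14 sixteen-membered (R,E)-allylic pyrrol-2-ylacetate macrolactone (lactone of 13 between the carboxyl group and the 10-hydroxyl)
Conditions: 2-methyl-6-nitrobenzoic anhydride, DMAP, Et3N, CH2Cl2 (2 mM, slow addition), rt
Reagents that add atoms: none
Why: Shiina macrolactonisation (mixed anhydride, acyl transfer by DMAP) under high dilution at room temperature, so the labile pyrrolylacetic acid is never heated. The carbinol oxygen is the nucleophile, so the (R) centre is retained, and a sixteen-membered ring with an (E)-alkene and a flat pyrrole closes without strain.

Step 9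
Reactants: 14 sixteen-membered (R,E)-allylic pyrrol-2-ylacetate macrolactone
Product: 17 (3S,4S)-trans-pyrrolophane acid (twelve-membered ring; C2 carboxyl on C3; (E)-prop-1-enyl on C4), via silyl ketene acetal 15 (not isolated), via rearranged bis-silyl ester 16 (not isolated)
Conditions: LiN(SiMe3)2 (3.5 equiv), Me3SiCl–Et3N, THF, −78 °C → rt, then 60 °C; 1 M HCl, 0 °C
Reagents that add atoms: none
Why: Ireland–Claisen rearrangement used as a macrolactone ring contraction. LiN(SiMe3)2 with Me3SiCl present silylates the pyrrole nitrogen and converts the lactone into ketene acetal 15, which on warming undergoes a concerted suprafacial [3,3] shift through a six-membered transition state: the ketene acetal carbon bonds to the distal alkene carbon as the allylic C–O bond breaks, and cold aqueous acid frees 17 from 16. The closest known reaction type is the Ireland–Claisen contraction of macrocyclic allylic lactones to carbocycles. The twelve-membered ring is closed by contraction of the sixteen-membered one, not by end-to-end cyclisation, and the exchange of an ester for a carboxylate plus a C–C σ bond pays for the ansa strain. C4 is set by 1,3-chirality transfer from the (R)-carbinol, whose methyl group sits pseudo-equatorial in the chair, so the (E)-alkene is attacked on one face and an (E)-propenyl group results. C3 is set by the ketene acetal geometry (pyrrolyl cis to O-silyl, the usual result for arylacetates with amide bases) combined with the chair, which places H-3 and H-4 anti and gives the trans pair. The step needs chair over boat and one ketene acetal geometry; the ten-atom tether between the two pseudo-equatorial positions is long enough not to force a boat, and C4 stays correct even if C3 leaks.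

Step 10
Reactants: 17 (3S,4S)-trans-pyrrolophane acid
Product: 18 methyl ester of 17
Conditions: Me3SiCHN2, PhMe/MeOH, 0 °C
Reagents that add atoms: (trimethylsilyl)diazomethane, C[Si](C)(C)C=[N+]=[N-]
Why: O-Methylation of the acid with (trimethylsilyl)diazomethane in methanol; the conditions are neutral, so C3 is not epimerised and the acid is not left to decarboxylate.

Step 11
Reactants: 18 methyl ester of 17
Product: 20 methyl (3S,4S)-4-(2-hydroxypropyl)pyrrolophane-3-carboxylate (C6 epimers), via B-alkyl-9-BBN adduct 19 (not isolated)
Conditions: 9-BBN, THF, rt → 50 °C; then NaBO3·4H2O, THF/H2O, rt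
Reagents that add atoms: sodium perborate tetrahydrate, [Na+].[O-]OB=O.O.O.O.O
Why: Hydroboration–oxidation with 9-BBN, whose bulk directs boron to the methyl-bearing alkene carbon C6, away from the branched C4; 9-BBN spares the ester and perborate oxidises the C–B bond without harming the pyrrole. The new carbinol centre forms unselectively, which does not matter because it is oxidised in step 12.

Step 12
Reactants: 20 methyl (3S,4S)-4-(2-hydroxypropyl)pyrrolophane-3-carboxylate (C6 epimers)
Product: 21 methyl (3S,4S)-4-(2-oxopropyl)pyrrolophane-3-carboxylate
Conditions: SO3·pyridine, DMSO, iPr2NEt, CH2Cl2, 0 °C; aq. NaHCO3 work-up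
Reagents that add atoms: none
Why: Parikh–Doering oxidation (activated DMSO) of the secondary alcohol to the methyl ketone; it is non-acidic and uses no electrophilic halogen or high-valent metal, so ring D and C3 survive.

Step 13
Reactants: 21 methyl (3S,4S)-4-(2-oxopropyl)pyrrolophane-3-carboxylate
Product: 23 (3S,4S,6S)-pyrrolophane δ-lactone (C2 as lactone carbonyl), via hydroxy ester 22 (not isolated)
Conditions: (R)-2-methyl-CBS-oxazaborolidine (0.3 equiv), BH3·SMe2, THF, −30 °C; MeOH; then PPTS (cat.), PhMe, 60 °C
Reagents that add atoms: none
Why: Corey–Bakshi–Shibata reduction: the (R)-oxazaborolidine binds the ketone with the larger CH2R group away from the catalyst and delivers hydride to give the (S)-carbinol at C6 (reagent control, methyl as the small group). Mild acid then closes the δ-lactone by transesterification, and the minor C6 epimer can be removed as a diastereomer.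

Step 14
Reactants: 23 (3S,4S,6S)-pyrrolophane δ-lactone; 24 methyl propiolate
Product: 25 lactol (2-hydroxy-2-(3-methoxy-3-oxoprop-1-ynyl) derivative of 23)
Conditions: 24, LiN(SiMe3)2, THF, −78 °C; then 23, −78 °C; AcOH quench at −78 °C
Reagents that add atoms: none
Why: Addition of a lithium acetylide to a lactone: at −78 °C the tetrahedral alkoxide is stable, so a single addition gives the lactol on protonation. Lithium methyl propiolate is weakly basic, so enolisation at C3 and deprotonation of the pyrrole N–H should be minor.

Step 15
Reactants: 25 lactol
Product: 27 spiro 4-methoxybutenolide (spiroketal at C2), via methoxyacrylate lactol 26 (not isolated)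
Conditions: NaOMe (0.2 equiv), MeOH, 0 °C → rt
Reagents that add atoms: methanol, CO
Why: Base-catalysed conjugate addition of methanol to the ynoate, β to the ester (the only activating group while C2 stays a hemiketal), followed by lactonisation of the hemiketal hydroxyl onto the cis ester; this is the standard route from γ-hydroxy ynoates to 4-methoxybutenolides. The alkene isomers interconvert under methoxide and are drained through the one that can lactonise.

Step 16
Reactants: 27 spiro 4-methoxybutenolide
Product: 29 (2R,3S,4S,6S)-spirolactam (4-methoxy-3-pyrrolin-2-one spiro-fused at C2), via lactol amide 28 (not isolated)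
Conditions: NH3 (7 M in MeOH), rt → 40 °C; evaporate; then CSA (cat.), 4 Å MS, CH2Cl2, rt
Reagents that add atoms: ammonia, N
Why: Ammonolysis of the acylal-type butenolide (acyl substitution, the hemiketal oxygen leaves) gives amide 28; acid then ionises the lactol to the pyranyl oxocarbenium ion, which the amide nitrogen closes in a 5-exo sense (dehydrative N,O-spiroketalisation). The spiro centre is set under equilibrating conditions, and the favoured isomer should keep ring D and the chain equatorial, the C–N bond axial (anomeric stabilisation) and the bulkier alkenyl carbon equatorial.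

Step 17
Reactants: 29 (2R,3S,4S,6S)-spirolactam
Product: 30 imidoyl triflate (3-methoxy-2H-pyrrol-5-yl triflate spiro-fused at C2)
Conditions: Tf2O, 2,6-di-tert-butyl-4-methylpyridine, CH2Cl2, −78 → 0 °C; used crude
Reagents that add atoms: trifluoromethanesulfonic anhydride, O=S(=O)(OS(=O)(=O)C(F)(F)F)C(F)(F)F
Why: O-Sulfonylation of the secondary lactam to the cyclic imidoyl triflate, the activation used for 4-methoxypyrrolinones in prodiginine synthesis; the hindered base buffers triflic acid so that the spiroaminal and ring D survive.

Step 18
Reactants: 30 imidoyl triflate; 31 [1-(tert-butoxycarbonyl)-1H-pyrrol-2-yl]boronic acid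
Product: 33 premarineosin A, via N-Boc-premarineosin A 32 (not isolated)
Conditions: Pd(PPh3)4 (cat.), K3PO4, dioxane/H2O (10:1), 80 °C; then NaOMe, MeOH/THF, rt
Reagents that add atoms: none
Why: Suzuki–Miyaura coupling of the imidoyl triflate with the 2-pyrrolylboronic acid forms the bond between rings A and B; methoxide then cleaves the activated N-Boc group by acyl transfer. No stereocentre is touched.

## Compound list

1 | 7-bromoheptanoic acid | OC(=O)CCCCCCBr | starting material
2 | 7-bromoheptanoyl chloride | ClC(=O)CCCCCCBr | intermediate
3 | ethyl 2-(1H-pyrrol-2-yl)acetate | CCOC(=O)Cc1ccc[nH]1 | starting material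
4 | ethyl 2-[5-(7-bromoheptanoyl)-1H-pyrrol-2-yl]acetate | CCOC(=O)Cc1ccc([nH]1)C(=O)CCCCCCBr | intermediate
5 | ethyl 2-[5-(7-bromoheptyl)-1H-pyrrol-2-yl]acetate | CCOC(=O)Cc1ccc(CCCCCCCBr)[nH]1 | intermediate
6 | (R)-but-3-yn-2-ol | C#C[C@@H](C)O | starting material
7 | (R)-tert-butyl(but-3-yn-2-yloxy)dimethylsilane | C#C[C@@H](C)O[Si](C)(C)C(C)(C)C | intermediate
8 | chlorobis(cyclopentadienyl)[(R,E)-3-(tert-butyldimethylsilyloxy)but-1-en-1-yl]zirconium | C[C@@H](O[Si](C)(C)C(C)(C)C)/C=C/[Zr](Cl)(C1C=CC=C1)C1C=CC=C1 | intermediate
9 | (R,E)-tert-butyl[(4-iodobut-3-en-2-yl)oxy]dimethylsilane | C[C@@H](O[Si](C)(C)C(C)(C)C)/C=C/I | intermediate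
10 | bromo{7-[5-(2-ethoxy-2-oxoethyl)-1H-pyrrol-2-yl]heptyl}zinc | CCOC(=O)Cc1ccc(CCCCCCC[Zn]Br)[nH]1 | intermediate
11 | ethyl 2-{5-[(8E,10R)-10-(tert-butyldimethylsilyloxy)undec-8-en-1-yl]-1H-pyrrol-2-yl}acetate | CCOC(=O)Cc1ccc(CCCCCCC/C=C/[C@@H](C)O[Si](C)(C)C(C)(C)C)[nH]1 | intermediate
12 | ethyl 2-{5-[(8E,10R)-10-hydroxyundec-8-en-1-yl]-1H-pyrrol-2-yl}acetate | CCOC(=O)Cc1ccc(CCCCCCC/C=C/[C@@H](C)O)[nH]1 | intermediate
13 | 2-{5-[(8E,10R)-10-hydroxyundec-8-en-1-yl]-1H-pyrrol-2-yl}acetic acid | OC(=O)Cc1ccc(CCCCCCC/C=C/[C@@H](C)O)[nH]1 | intermediate
14 | sixteen-membered (R,E)-allylic pyrrol-2-ylacetate macrolactone | C1CCCCCc2ccc(CC(=O)O[C@H](C)/C=C/C1)[nH]2 | intermediate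
15 | N-trimethylsilyl trimethylsilyl ketene acetal of 14 (pyrrolyl cis to OSiMe3) | C1CCCCCc2ccc(/C=C(\O[Si](C)(C)C)O[C@H](C)/C=C/C1)n2[Si](C)(C)C | intermediate
16 | trimethylsilyl ester of N-trimethylsilyl-17 | C/C=C/[C@@H]1CCCCCCCc2ccc(n2[Si](C)(C)C)[C@H]1C(=O)O[Si](C)(C)C | intermediate
17 | (3S,4S)-trans-pyrrolophane acid, carboxyl on C3, (E)-prop-1-enyl on C4 | C/C=C/[C@@H]1CCCCCCCc2ccc([nH]2)[C@H]1C(=O)O | intermediate
18 | methyl ester of 17 | C/C=C/[C@@H]1CCCCCCCc2ccc([nH]2)[C@H]1C(=O)OC | intermediate
19 | B-alkyl-9-BBN adduct of 18, boron on C6 (C6 epimers) | CC(C[C@@H]1CCCCCCCc2ccc([nH]2)[C@H]1C(=O)OC)B1C2CCCC1CCC2 | intermediate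
20 | methyl (3S,4S)-4-(2-hydroxypropyl)pyrrolophane-3-carboxylate (C6 epimers) | CC(O)C[C@@H]1CCCCCCCc2ccc([nH]2)[C@H]1C(=O)OC | intermediate
21 | methyl (3S,4S)-4-(2-oxopropyl)pyrrolophane-3-carboxylate | CC(=O)C[C@@H]1CCCCCCCc2ccc([nH]2)[C@H]1C(=O)OC | intermediate
22 | methyl (3S,4S)-4-[(S)-2-hydroxypropyl]pyrrolophane-3-carboxylate | C[C@H](O)C[C@@H]1CCCCCCCc2ccc([nH]2)[C@H]1C(=O)OC | intermediate
23 | (3S,4S,6S)-pyrrolophane δ-lactone, C2 as lactone carbonyl | O=C1O[C@@H](C)C[C@@H]2CCCCCCCc3ccc([nH]3)[C@H]21 | intermediate
24 | methyl propiolate | C#CC(=O)OC | starting material
25 | lactol: 2-hydroxy-2-(3-methoxy-3-oxoprop-1-ynyl) derivative of 23 (C2 anomers) | COC(=O)C#CC1(O)O[C@@H](C)C[C@@H]2CCCCCCCc3ccc([nH]3)[C@H]21 | intermediate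
26 | lactol with (E)-1-methoxy-3-methoxy-3-oxoprop-1-enyl group at C2 | CO/C(=C/C(=O)OC)C1(O)O[C@@H](C)C[C@@H]2CCCCCCCc3ccc([nH]3)[C@H]21 | intermediate
27 | spiro 4-methoxybutenolide (4-methoxyfuran-2(5H)-one spiro-fused at C2; spiroketal anomers) | COC1=CC(=O)OC12O[C@@H](C)C[C@@H]1CCCCCCCc3ccc([nH]3)[C@H]12 | intermediate
28 | lactol with (E)-3-amino-1-methoxy-3-oxoprop-1-enyl group at C2 | CO/C(=C/C(N)=O)C1(O)O[C@@H](C)C[C@@H]2CCCCCCCc3ccc([nH]3)[C@H]21 | intermediate
29 | (2R,3S,4S,6S)-spirolactam (4-methoxy-1,5-dihydro-2H-pyrrol-2-one spiro-fused at C2) | COC1=CC(=O)N[C@]12O[C@@H](C)C[C@@H]1CCCCCCCc3ccc([nH]3)[C@H]12 | intermediate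
30 | imidoyl triflate of 29 | COC1=CC(OS(=O)(=O)C(F)(F)F)=N[C@]12O[C@@H](C)C[C@@H]1CCCCCCCc3ccc([nH]3)[C@H]12 | intermediate
31 | [1-(tert-butoxycarbonyl)-1H-pyrrol-2-yl]boronic acid | CC(C)(C)OC(=O)n1cccc1B(O)O | starting material
32 | N-Boc-premarineosin A (Boc on ring A nitrogen) | COC1=CC(c2cccn2C(=O)OC(C)(C)C)=N[C@]12O[C@@H](C)C[C@@H]1CCCCCCCc3ccc([nH]3)[C@H]12 | intermediate
33 | premarineosin A, (2R,3S,4S,6S) | COC1=CC(c2ccc[nH]2)=N[C@]12O[C@@H](C)C[C@@H]1CCCCCCCc3ccc([nH]3)[C@H]12 | target

## Step count and least certain steps

Total: 18 steps. Longest linear sequence: 16 steps (steps 1–3 and 6–18, from 1); steps 4 and 5 form the two-step branch to 9.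

Step 9 (key step). The rearrangement may leak through a boat-like transition state, or enolisation may give the ketene acetal with pyrrolyl trans to O-silyl; either erodes the configuration at C3, because medium-ring constraints can override the acyclic chair preference. The N-silyl group that must sit inside the forming ansa ring may also slow the shift. The fallback replaces kinetic with thermodynamic control of C3. It sets out from 14: the contraction is run as before and the C3-epimeric cis acid F1 is accepted, since C4 depends only on the (R)-carbinol and the (E)-alkene. F1 is esterified with Me3SiCHN2 to the cis methyl ester F2, which is equilibrated at C3 with DBU in toluene at 60 °C. The trans ester, in which ester and propenyl groups can both avoid the ring interior, should dominate. The route is rejoined at 18.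

Step 16. Ammonia may add to and displace the methoxy group at the β-carbon (vinylogous substitution) instead of attacking the lactone carbonyl, because 4-methoxybutenolides are electrophilic at both sites. The preference at the spiro centre under acid may also be incomplete. The fallback brings nitrogen to C2 first and never exposes the methoxyenoate to free ammonia. It sets out from 27: Me3SiN3 with catalytic Me3SiOTf in CH2Cl2 at −40 °C ionises the acyloxy ketal to the pyranyl oxocarbenium ion, which azide captures (axially, as in glycosyl azide formation) to give, after aqueous work-up, the azido acid F3. PMe3 in toluene (rt → 60 °C) then effects Staudinger reduction, and the iminophosphorane is acylated by the cis carboxylic acid to close the lactam. The route is rejoined at 29.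

Step 15. Methoxide may add through the ring-opened hydroxy-ynone tautomer of 25, the more reactive acceptor, which would place the methoxy group on the carbon next to the ester. The fallback locks the ring first. It sets out from 25: CSA and HC(OMe)3 in MeOH give the methyl ketal F4; NaOMe in MeOH then adds β to the ester, the only activating group left, to give the (E)-β-methoxyacrylate ketal F5; TsOH·H2O (cat.) in MeCN/H2O hydrolyses the ketal and lactonises. The route is rejoined at 27.

Step 13. Reagent control at C6 may be insufficient, because oxazaborolidine reductions distinguish a methyl group from an unbranched CH2 only moderately and the substrate's own bias is unknown. The fallback uses both C6 epimers and sets the centre by inversion. It sets out from 20, bypassing 21 and 22: PPTS in toluene at 60 °C lactonises both epimers to 23 and its C6 epimer, the (6R)-lactone F6, which are separated. F6 is opened with LiOH to the (6R)-hydroxy acid F7, which is closed with PPh3 and DIAD under dilution (Mitsunobu lactonisation, inversion at C6). Both epimers converge on 23.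

Step 6. The alkylzinc may be protonated by the pyrrole N–H or the acidic α-CH2 during the warm zinc insertion, and β-hydride elimination may intrude in the coupling. The fallback is a cross-electrophile coupling in which no alkylmetal accumulates. It sets out from 5 and 9: NiBr2(dme), 4,4'-di-tert-butyl-2,2'-bipyridine, Mn powder and NaI in DMA at rt. The alkyl radical is captured at nickel, and the method is known to tolerate N–H and retain alkene geometry. The route is rejoined at 11; no new compound is made.

Step 17 (with the coupling of step 18). Tf2O may attack the electron-rich ring D, adventitious triflic acid may ionise the spiroaminal, and the imidoyl triflate may hydrolyse in the aqueous coupling. The fallback activates the lactam through sulfur under neutral conditions. It sets out from 29: Lawesson's reagent in toluene at 60 °C gives the thiolactam F8, and MeI with K2CO3 in acetone gives the methylthio-2H-pyrrole F9. Liebeskind–Srogl coupling with 31 (Pd2(dba)3, tri(2-furyl)phosphine, copper thiophene-2-carboxylate CuO2CC4H3S, THF, 50 °C) then forms the bond to ring A. The route is rejoined at 32, which is deprotected as in step 18.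

## Further compounds

F1 | step 9 | (3R,4S)-cis-pyrrolophane acid (C3 epimer of 17) | C/C=C/[C@@H]1CCCCCCCc2ccc([nH]2)[C@@H]1C(=O)O
F2 | step 9 | methyl ester of F1 | C/C=C/[C@@H]1CCCCCCCc2ccc([nH]2)[C@@H]1C(=O)OC
F3 | step 16 | azido acid: 2-azidopyran bearing an (E)-2-carboxy-1-methoxyvinyl group at C2 | CO/C(=C/C(O)=O)[C@]1(N=[N+]=[N-])O[C@@H](C)C[C@@H]2CCCCCCCc3ccc([nH]3)[C@H]21
F4 | step 15 | methyl ketal of 25 | COC(=O)C#CC1(OC)O[C@@H](C)C[C@@H]2CCCCCCCc3ccc([nH]3)[C@H]21
F5 | step 15 | methyl ketal with (E)-1-methoxy-3-methoxy-3-oxoprop-1-enyl group at C2 | CO/C(=C/C(=O)OC)C1(OC)O[C@@H](C)C[C@@H]2CCCCCCCc3ccc([nH]3)[C@H]21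
F6 | step 13 | (3S,4S,6R)-pyrrolophane δ-lactone (C6 epimer of 23) | O=C1O[C@H](C)C[C@@H]2CCCCCCCc3ccc([nH]3)[C@H]21
F7 | step 13 | (3S,4S)-4-[(R)-2-hydroxypropyl]pyrrolophane-3-carboxylic acid | C[C@@H](O)C[C@@H]1CCCCCCCc2ccc([nH]2)[C@H]1C(=O)O
F8 | step 17 | thiolactam of 29 | COC1=CC(=S)N[C@]12O[C@@H](C)C[C@@H]1CCCCCCCc3ccc([nH]3)[C@H]12
F9 | step 17 | 5-methylthio-3-methoxy-2H-pyrrole spiro-fused at C2 (S-methyl thioimidate of F8) | COC1=CC(SC)=N[C@]12O[C@@H](C)C[C@@H]1CCCCCCCc3ccc([nH]3)[C@H]12
F0 | step 6 | none | none
A1 | alternative 1 | pyran methyl glycoside with ethynyl at C3 and non-8-ynyl at C4 | CO[C@H]1O[C@@H](C)C[C@H](CCCCCCCC#C)[C@H]1C#C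
A2 | alternative 1 | pyran-fused thirteen-membered cyclic 1,3-diyne | CO[C@H]1O[C@@H](C)C[C@@H]2CCCCCCCC#CC#C[C@H]21
A3 | alternative 2 | 2-alkoxy-3-methoxybipyrrole carbinol (C3 hydroxyl beside ring D, ansa ring in place, Boc on ring A) | COc1cc(-c2cccn2C(=O)OC(C)(C)C)[nH]c1O[C@@H](C)C[C@@H]1CCCCCCCc2ccc([nH]2)C1O
A4 | alternative 2 | premarineosin A with Boc on the ring A nitrogen | COC1=CC(c2cccn2C(=O)OC(C)(C)C)=N[C@]12O[C@@H](C)C[C@@H]1CCCCCCCc3ccc([nH]3)[C@H]12
A5 | alternative 3 | lactone-fused cyclotridecane-1,4-dione | O=C1O[C@@H](C)C[C@@H]2CCCCCCCC(=O)CCC(=O)[C@H]21
A6 | alternative 3 | pyrrolophane δ-lactone (identical with 23) | O=C1O[C@@H](C)C[C@@H]2CCCCCCCc3ccc([nH]3)[C@H]21
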